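**Retrosynthetic overview**
- The route rests on ring A of the coumarin (C4a, C5, C6, C7, C8, C8a): its oxygens on C5 (OMe), C7 (OH) and C8a (O1) stand 1,3,5 to one another, and C4 sits on C4a between C5 and C8a.
- Ring A is cut into 3-(triisopropylsilyloxy)cyclobutenone 18 (C8a, C6, C7, C8 with O1 and O7) and 1-methoxyalkyne 15 (C5≡C4a, carrying C4, C3, the chroman and C2); they are joined by a vinylketene [2+2]/4π/6π cascade that leaves O1 as a free phenol.
- The lactone ring is closed afterwards: O1–C2 by oxidative lactonisation of phenol-alcohol 24, C3=C4 by quinone dehydrogenation, and the O7 silyl ether is cleaved last.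
- Alkyne 15 comes from lithium methoxyacetylide and primary iodide 12; C2 is carried as CH2OBn, because a leaving group β to an ester would be lost by elimination and a 3-methoxyprop-2-ynyl sulfonate is too prone to ionise for an enolate alkylation.
- Iodide 12 derives from arylacetate 7 (chromenylation of 2,4-dihydroxyacetophenone, hydrogenation, oxidative aryl shift); ring order: dimethylpyran ring of the chroman (step 1), ring A (step 11), lactone ring (step 13).

Key step: step 11

Assumption: the target has no stereocentre; C3 is carried as a racemate from 10 to 27 and becomes sp2 in step 14.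

**Route**

Step 1
Reactants: 1 2,4-dihydroxyacetophenone; 2 3-methylbut-2-enal
Product: 4 1-(5-hydroxy-2,2-dimethyl-2H-chromen-6-yl)ethan-1-one, via quinone methide 3 (not isolated)
Conditions: pyridine, 140 °C, sealed tube
Reagents that add atoms: none
Why: Base-mediated chromenylation (aldol-type attack of the carbon between the two hydroxyls on the enal, dehydration to 3, 6π-oxa-electrocyclisation); the acetyl-chelated 2-OH stays out of the ring, so the 4-oxygen closes the pyran and the acetyl group ends up on C6 next to the free 5-OH.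

Step 2
Reactants: 4 1-(5-hydroxy-2,2-dimethyl-2H-chromen-6-yl)ethan-1-one
Product: 5 1-(5-methoxy-2,2-dimethyl-2H-chromen-6-yl)ethan-1-one
Conditions: MeI, K2CO3, DMF, 50 °C
Reagents that add atoms: iodomethane, CI
Why: Williamson O-methylation; the polar solvent and mild heating should overcome the hydrogen bond of the chelated phenol, and carbonate is too weak to enolise the ketone.

Step 3
Reactants: 5 1-(5-methoxy-2,2-dimethyl-2H-chromen-6-yl)ethan-1-one
Product: 6 1-(5-methoxy-2,2-dimethylchroman-6-yl)ethan-1-one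
Conditions: H2 (1 atm), 10% Pd/C, EtOAc, rt
Reagents that add atoms: none
Why: Catalytic hydrogenation of the styrene-type chromene double bond, which should be reduced well before the electron-rich aryl ketone.

Step 4
Reactants: 6 1-(5-methoxy-2,2-dimethylchroman-6-yl)ethan-1-one
Product: 7 methyl 2-(5-methoxy-2,2-dimethylchroman-6-yl)acetate
Conditions: PhI(OAc)2, H2SO4, HC(OMe)3/MeOH, 60 °C
Reagents that add atoms: methanol, CO
Why: Hypervalent-iodine oxidative 1,2-aryl migration of an aryl methyl ketone to a methyl arylacetate; the 2,4-dioxygenated aryl group is a good migrating group, and the double bond that would interfere was removed in step 3.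

Step 5
Reactants: 7 methyl 2-(5-methoxy-2,2-dimethylchroman-6-yl)acetate; 8 benzyl chloromethyl ether
Product: 10 methyl 3-(benzyloxy)-2-(5-methoxy-2,2-dimethylchroman-6-yl)propanoate (racemic), via lithium enolate 9 (not isolated)
Conditions: LiN(iPr)2, THF, −78 °C; then 8, −78 to 0 °C
Reagents that add atoms: none
Why: Ester enolate C-alkylation with a reactive α-chloro ether; it introduces the carbon that becomes C2 and sets the C3 centre as a racemate, which needs no control because it is destroyed in step 14.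

Step 6
Reactants: 10 methyl 3-(benzyloxy)-2-(5-methoxy-2,2-dimethylchroman-6-yl)propanoate
Product: 11 3-(benzyloxy)-2-(5-methoxy-2,2-dimethylchroman-6-yl)propan-1-ol (racemic)
Conditions: LiAlH4, THF, 0 °C
Reagents that add atoms: none
Why: Hydride reduction of the ester to the primary alcohol (the future C4), which at 0 °C should outrun β-elimination of benzyloxide.

Step 7
Reactants: 11 3-(benzyloxy)-2-(5-methoxy-2,2-dimethylchroman-6-yl)propan-1-ol
Product: 12 6-[1-(benzyloxy)-3-iodopropan-2-yl]-5-methoxy-2,2-dimethylchroman (racemic)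
Conditions: I2, PPh3, imidazole, CH2Cl2, 0 °C to rt
Reagents that add atoms: iodine, II
Why: Appel-type iodination of a primary alcohol under buffered conditions; an iodide is chosen over a sulfonate because it is far less prone to aryl-assisted ionisation next to the electron-rich ring.

Step 8
Reactants: 12 6-[1-(benzyloxy)-3-iodopropan-2-yl]-5-methoxy-2,2-dimethylchroman; 13 2-chloro-1,1-dimethoxyethane
Product: 15 6-[1-(benzyloxy)-5-methoxypent-4-yn-2-yl]-5-methoxy-2,2-dimethylchroman (racemic), via lithium methoxyacetylide 14 (not isolated)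
Conditions: 13, LiNEt2 (3 equiv per 13), THF, 0 °C; then 12, DMPU, −20 °C to rt; NaHCO3 work-up
Reagents that add atoms: none
Why: Two eliminations and a deprotonation convert the α-chloro acetal into 14, which displaces the primary iodide (SN2 acetylide alkylation, forming C4–C4a); the ynol ether is stable to base and is kept away from acid in the work-up.

Step 9
Reactants: 16 3-ethoxycyclobut-2-en-1-one
Product: 17 cyclobutane-1,3-dione
Conditions: aq. HCl, THF, 0 °C to rt
Reagents that add atoms: water, O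
Why: Acid hydrolysis of a vinylogous ester to the 1,3-dione.

Step 10
Reactants: 17 cyclobutane-1,3-dione
Product: 18 3-(triisopropylsilyloxy)cyclobut-2-en-1-one
Conditions: iPr3SiCl, Et3N, CH2Cl2, 0 °C; non-aqueous work-up
Reagents that add atoms: chlorotri(propan-2-yl)silane, CC(C)[Si](Cl)(C(C)C)C(C)C
Why: O-silylation of the acidic enol form of the dione gives the silyl enol ether, and the bulky silyl group should give it enough hydrolytic stability to be handled.

Step 11
Reactants: 15 6-[1-(benzyloxy)-5-methoxypent-4-yn-2-yl]-5-methoxy-2,2-dimethylchroman; 18 3-(triisopropylsilyloxy)cyclobut-2-en-1-one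
Product: 23 2-[3-(benzyloxy)-2-(5-methoxy-2,2-dimethylchroman-6-yl)propyl]-3-methoxy-5-(triisopropylsilyloxy)phenol (racemic), via vinylketene 19 (not isolated), via vinylcyclobutenone 20 (not isolated), via dienylketene 21 (not isolated), via cyclohexadienone 22 (not isolated)
Conditions: 18 (1.5 equiv), toluene, 110 °C, sealed tube
Reagents that add atoms: none
Why: On heating, 18 should open by 4π electrocyclic cleavage to vinylketene 19, whose ketene carbon (future C8a) is attacked by the alkyl-bearing, nucleophilic carbon of the ynol ether (C4a) while the methoxy-bearing carbon (C5) bonds to the ketene α-carbon (C6), giving 20. Strain-driven, reversible conrotatory 4π opening of 20 gives dienylketene 21, and ring A closes by disrotatory 6π electrocyclisation (C8–C8a) to 22, which tautomerises to phenol 23. The closest known reaction is the Danheiser benzannulation of cyclobutenone-derived vinylketenes with alkoxyalkynes; the 3-silyloxy group on the cyclobutenone is the less tested variable and is expected mainly to raise the opening temperature, which a methyl ynol ether (no retro-ene path) should tolerate. No stereocentre is formed, and the racemic C3 centre is a spectator. The only selectivity needed is the regiochemistry of the ketene–alkyne [2+2] step, which the polarisation of the ynol ether secures, so OMe arrives on C5, the silyl ether on C7 and the free hydroxyl on C8a beside the side chain. The benzyl ether, the aryl ethers and the chroman should be inert under these neutral thermal conditions.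

Step 12
Reactants: 23 2-[3-(benzyloxy)-2-(5-methoxy-2,2-dimethylchroman-6-yl)propyl]-3-methoxy-5-(triisopropylsilyloxy)phenol
Product: 24 2-[3-hydroxy-2-(5-methoxy-2,2-dimethylchroman-6-yl)propyl]-3-methoxy-5-(triisopropylsilyloxy)phenol (racemic)
Conditions: H2 (1 atm), 10% Pd/C, EtOAc/EtOH, rt
Reagents that add atoms: none
Why: Hydrogenolysis of the benzyl ether; the aryl silyl ether, the methyl ethers and the chroman are not cleaved under these conditions.

Step 13
Reactants: 24 2-[3-hydroxy-2-(5-methoxy-2,2-dimethylchroman-6-yl)propyl]-3-methoxy-5-(triisopropylsilyloxy)phenol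
Product: 27 5-methoxy-3-(5-methoxy-2,2-dimethylchroman-6-yl)-7-(triisopropylsilyloxy)chroman-2-one (racemic), via hydroxy aldehyde 25 (not isolated), via lactol 26 (not isolated)
Conditions: [C5H5NH][CrO3Cl] (pyridinium chlorochromate), NaOAc, 4 Å MS, CH2Cl2, rt
Reagents that add atoms: none
Why: Oxidative lactonisation forming O1–C2: the primary alcohol is oxidised to aldehyde 25, the neighbouring phenol traps it as chroman-2-ol 26 (which also masks the phenol), and a second oxidation gives the lactone; acetate buffers the medium.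

Step 14
Reactants: 27 5-methoxy-3-(5-methoxy-2,2-dimethylchroman-6-yl)-7-(triisopropylsilyloxy)chroman-2-one
Product: 28 5-methoxy-3-(5-methoxy-2,2-dimethylchroman-6-yl)-7-(triisopropylsilyloxy)-2H-chromen-2-one
Conditions: DDQ (1.1 equiv), 1,4-dioxane, 60 °C
Reagents that add atoms: none
Why: Quinone dehydrogenation by hydride abstraction from C4 (benzylic to ring A and para to the C7 silyloxy group) and loss of the acidic C3 proton; the chroman CH2 has only ortho oxygens and should react more slowly, so a small excess at moderate temperature is used, and the C3 stereocentre disappears here.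

Step 15
Reactants: 28 5-methoxy-3-(5-methoxy-2,2-dimethylchroman-6-yl)-7-(triisopropylsilyloxy)-2H-chromen-2-one
Product: 29 7-hydroxy-5-methoxy-3-(5-methoxy-2,2-dimethylchroman-6-yl)-2H-chromen-2-one (target)
Conditions: Bu4NF, AcOH, THF, 0 °C
Reagents that add atoms: none
Why: Fluoride cleavage of the aryl silyl ether; acetic acid buffers the phenoxide so that the coumarin lactone is not opened.

**Compound list**
1 | 2,4-dihydroxyacetophenone | CC(=O)c1ccc(O)cc1O | starting material
2 | 3-methylbut-2-enal | CC(C)=CC=O | starting material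
3 | 4-acetyl-3-hydroxy-2-(3-methylbut-2-en-1-ylidene)cyclohexa-3,5-dien-1-one (quinone methide) | CC(=O)C1=C(O)C(=CC=C(C)C)C(=O)C=C1 | intermediate
4 | 1-(5-hydroxy-2,2-dimethyl-2H-chromen-6-yl)ethan-1-one | CC(=O)c1ccc2OC(C)(C)C=Cc2c1O | intermediate
5 | 1-(5-methoxy-2,2-dimethyl-2H-chromen-6-yl)ethan-1-one | CC(=O)c1ccc2OC(C)(C)C=Cc2c1OC | intermediate
6 | 1-(5-methoxy-2,2-dimethylchroman-6-yl)ethan-1-one | CC(=O)c1ccc2OC(C)(C)CCc2c1OC | intermediate
7 | methyl 2-(5-methoxy-2,2-dimethylchroman-6-yl)acetate | COC(=O)Cc1ccc2OC(C)(C)CCc2c1OC | intermediate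
8 | benzyl chloromethyl ether | ClCOCc1ccccc1 | starting material
9 | lithium enolate of 7 | COC(O[Li])=Cc1ccc2OC(C)(C)CCc2c1OC | intermediate
10 | methyl 3-(benzyloxy)-2-(5-methoxy-2,2-dimethylchroman-6-yl)propanoate (racemic) | COC(=O)C(COCc1ccccc1)c1ccc2OC(C)(C)CCc2c1OC | intermediate
11 | 3-(benzyloxy)-2-(5-methoxy-2,2-dimethylchroman-6-yl)propan-1-ol (racemic) | OCC(COCc1ccccc1)c1ccc2OC(C)(C)CCc2c1OC | intermediate
12 | 6-[1-(benzyloxy)-3-iodopropan-2-yl]-5-methoxy-2,2-dimethylchroman (racemic) | ICC(COCc1ccccc1)c1ccc2OC(C)(C)CCc2c1OC | intermediate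
13 | 2-chloro-1,1-dimethoxyethane (chloroacetaldehyde dimethyl acetal) | COC(CCl)OC | starting material
14 | lithium methoxyacetylide | [Li]C#COC | intermediate
15 | 6-[1-(benzyloxy)-5-methoxypent-4-yn-2-yl]-5-methoxy-2,2-dimethylchroman (racemic) | COC#CCC(COCc1ccccc1)c1ccc2OC(C)(C)CCc2c1OC | intermediate
16 | 3-ethoxycyclobut-2-en-1-one | CCOC1=CC(=O)C1 | starting material
17 | cyclobutane-1,3-dione | O=C1CC(=O)C1 | intermediate
18 | 3-(triisopropylsilyloxy)cyclobut-2-en-1-one | O=C1CC(O[Si](C(C)C)(C(C)C)C(C)C)=C1 | intermediate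
19 | 3-(triisopropylsilyloxy)buta-1,3-dien-1-one (vinylketene) | O=C=CC(=C)O[Si](C(C)C)(C(C)C)C(C)C | intermediate
20 | 2-[3-(benzyloxy)-2-(5-methoxy-2,2-dimethylchroman-6-yl)propyl]-3-methoxy-4-[1-(triisopropylsilyloxy)ethenyl]cyclobut-2-en-1-one (mixture of diastereomers) | COC1=C(CC(COCc2ccccc2)c2ccc3OC(C)(C)CCc3c2OC)C(=O)C1C(=C)O[Si](C(C)C)(C(C)C)C(C)C | intermediate
21 | (3E)-2-[3-(benzyloxy)-2-(5-methoxy-2,2-dimethylchroman-6-yl)propyl]-3-methoxy-5-(triisopropylsilyloxy)hexa-1,3,5-trien-1-one (dienylketene) | CO/C(C(=C=O)CC(COCc1ccccc1)c1ccc2OC(C)(C)CCc2c1OC)=C/C(=C)O[Si](C(C)C)(C(C)C)C(C)C | intermediate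
22 | 2-[3-(benzyloxy)-2-(5-methoxy-2,2-dimethylchroman-6-yl)propyl]-3-methoxy-5-(triisopropylsilyloxy)cyclohexa-2,4-dien-1-one | COC1=C(CC(COCc2ccccc2)c2ccc3OC(C)(C)CCc3c2OC)C(=O)CC(O[Si](C(C)C)(C(C)C)C(C)C)=C1 | intermediate
23 | 2-[3-(benzyloxy)-2-(5-methoxy-2,2-dimethylchroman-6-yl)propyl]-3-methoxy-5-(triisopropylsilyloxy)phenol (racemic) | COc1cc(O[Si](C(C)C)(C(C)C)C(C)C)cc(O)c1CC(COCc1ccccc1)c1ccc2OC(C)(C)CCc2c1OC | intermediate
24 | 2-[3-hydroxy-2-(5-methoxy-2,2-dimethylchroman-6-yl)propyl]-3-methoxy-5-(triisopropylsilyloxy)phenol (racemic) | COc1cc(O[Si](C(C)C)(C(C)C)C(C)C)cc(O)c1CC(CO)c1ccc2OC(C)(C)CCc2c1OC | intermediate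
25 | 3-[2-hydroxy-6-methoxy-4-(triisopropylsilyloxy)phenyl]-2-(5-methoxy-2,2-dimethylchroman-6-yl)propanal (racemic) | COc1cc(O[Si](C(C)C)(C(C)C)C(C)C)cc(O)c1CC(C=O)c1ccc2OC(C)(C)CCc2c1OC | intermediate
26 | 5-methoxy-3-(5-methoxy-2,2-dimethylchroman-6-yl)-7-(triisopropylsilyloxy)chroman-2-ol (mixture of diastereomers) | COc1cc(O[Si](C(C)C)(C(C)C)C(C)C)cc2OC(O)C(c3ccc4OC(C)(C)CCc4c3OC)Cc12 | intermediate
27 | 5-methoxy-3-(5-methoxy-2,2-dimethylchroman-6-yl)-7-(triisopropylsilyloxy)chroman-2-one (racemic) | COc1cc(O[Si](C(C)C)(C(C)C)C(C)C)cc2OC(=O)C(c3ccc4OC(C)(C)CCc4c3OC)Cc12 | intermediate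
28 | 5-methoxy-3-(5-methoxy-2,2-dimethylchroman-6-yl)-7-(triisopropylsilyloxy)-2H-chromen-2-one | COc1cc(O[Si](C(C)C)(C(C)C)C(C)C)cc2oc(=O)c(-c3ccc4OC(C)(C)CCc4c3OC)cc12 | intermediate
29 | 7-hydroxy-5-methoxy-3-(5-methoxy-2,2-dimethylchroman-6-yl)-2H-chromen-2-one | COc1c(-c2cc3c(OC)cc(O)cc3oc2=O)ccc2c1CCC(C)(C)O2 | target

**Step count**
Total: 15 steps. Longest linear sequence: 13 steps (steps 1–8 and 11–15); the cyclobutenone branch (steps 9 and 10) is convergent.

**Steps most likely to fail**

1. Step 11. The donor-stabilised cyclobutenone may open too slowly, so that the vinylketene is scarce while the ynol ether degrades; the vinylketene may also dimerise or acylate the phenol of the product. The fallback uses known chemistry and buys ring A instead of building it. It sets out from 7: saponification (LiOH, THF/H2O) should give 2-(5-methoxy-2,2-dimethylchroman-6-yl)acetic acid F1. Perkin condensation of this acid with purchased 2,4-dihydroxy-6-methoxybenzaldehyde (Ac2O, Et3N, 120 °C) should give 5-methoxy-3-(5-methoxy-2,2-dimethylchroman-6-yl)-2-oxo-2H-chromen-7-yl acetate F2. Cleavage of the acetate (K2CO3, MeOH) brings the route back at 29.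

2. Step 8. Elimination across the benzylic C–H bond β to the iodide may compete with a slow substitution at the β-branched carbon. The fallback removes that hydrogen by making C3 sp2 during the alkylation. It sets out from 7: α-methylenation (paraformaldehyde, K2CO3, Bu4NI, toluene, 80 °C) should give methyl 2-(5-methoxy-2,2-dimethylchroman-6-yl)prop-2-enoate F3. Reduction (iBu2AlH, CH2Cl2, −78 °C) should give 2-(5-methoxy-2,2-dimethylchroman-6-yl)prop-2-en-1-ol F4, and CBr4/PPh3 should give 6-(3-bromoprop-1-en-2-yl)-5-methoxy-2,2-dimethylchroman F5. Alkylation of 14 with this allylic bromide (THF/DMPU, −78 to 0 °C) should give 5-methoxy-6-(5-methoxypent-1-en-4-yn-2-yl)-2,2-dimethylchroman F6. Benzannulation with 18 as in step 11 should give 3-methoxy-2-[2-(5-methoxy-2,2-dimethylchroman-6-yl)prop-2-en-1-yl]-5-(triisopropylsilyloxy)phenol F7. Hydroboration–oxidation (9-BBN, THF; NaBO3·4H2O) brings the route back at 24.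

3. Step 13. The chromium reagent may oxidise the electron-rich free phenol before the lactol has formed. The fallback masks the phenol before any oxidation. It sets out from 23: Boc2O and catalytic DMAP should give 2-[3-(benzyloxy)-2-(5-methoxy-2,2-dimethylchroman-6-yl)propyl]-3-methoxy-5-(triisopropylsilyloxy)phenyl tert-butyl carbonate F8. Hydrogenolysis (H2, Pd/C) should give tert-butyl 2-[3-hydroxy-2-(5-methoxy-2,2-dimethylchroman-6-yl)propyl]-3-methoxy-5-(triisopropylsilyloxy)phenyl carbonate F9. Oxidation (TEMPO, PhI(OAc)2, MeCN/H2O) should give 3-[2-(tert-butoxycarbonyloxy)-6-methoxy-4-(triisopropylsilyloxy)phenyl]-2-(5-methoxy-2,2-dimethylchroman-6-yl)propanoic acid F10. CF3CO2H in CH2Cl2 removes the carbonate and lactonises the hydroxy acid, which brings the route back at 27.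

**Further compounds**
F1 | step 11 | 2-(5-methoxy-2,2-dimethylchroman-6-yl)acetic acid | OC(=O)Cc1ccc2OC(C)(C)CCc2c1OC
F2 | step 11 | 5-methoxy-3-(5-methoxy-2,2-dimethylchroman-6-yl)-2-oxo-2H-chromen-7-yl acetate | CC(=O)Oc1cc(OC)c2cc(-c3ccc4OC(C)(C)CCc4c3OC)c(=O)oc2c1
F3 | step 8 | methyl 2-(5-methoxy-2,2-dimethylchroman-6-yl)prop-2-enoate | COC(=O)C(=C)c1ccc2OC(C)(C)CCc2c1OC
F4 | step 8 | 2-(5-methoxy-2,2-dimethylchroman-6-yl)prop-2-en-1-ol | OCC(=C)c1ccc2OC(C)(C)CCc2c1OC
F5 | step 8 | 6-(3-bromoprop-1-en-2-yl)-5-methoxy-2,2-dimethylchroman | BrCC(=C)c1ccc2OC(C)(C)CCc2c1OC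
F6 | step 8 | 5-methoxy-6-(5-methoxypent-1-en-4-yn-2-yl)-2,2-dimethylchroman | COC#CCC(=C)c1ccc2OC(C)(C)CCc2c1OC
F7 | step 8 | 3-methoxy-2-[2-(5-methoxy-2,2-dimethylchroman-6-yl)prop-2-en-1-yl]-5-(triisopropylsilyloxy)phenol | COc1cc(O[Si](C(C)C)(C(C)C)C(C)C)cc(O)c1CC(=C)c1ccc2OC(C)(C)CCc2c1OC
F8 | step 13 | 2-[3-(benzyloxy)-2-(5-methoxy-2,2-dimethylchroman-6-yl)propyl]-3-methoxy-5-(triisopropylsilyloxy)phenyl tert-butyl carbonate (racemic) | COc1cc(O[Si](C(C)C)(C(C)C)C(C)C)cc(OC(=O)OC(C)(C)C)c1CC(COCc1ccccc1)c1ccc2OC(C)(C)CCc2c1OC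
F9 | step 13 | tert-butyl 2-[3-hydroxy-2-(5-methoxy-2,2-dimethylchroman-6-yl)propyl]-3-methoxy-5-(triisopropylsilyloxy)phenyl carbonate (racemic) | COc1cc(O[Si](C(C)C)(C(C)C)C(C)C)cc(OC(=O)OC(C)(C)C)c1CC(CO)c1ccc2OC(C)(C)CCc2c1OC
F10 | step 13 | 3-[2-(tert-butoxycarbonyloxy)-6-methoxy-4-(triisopropylsilyloxy)phenyl]-2-(5-methoxy-2,2-dimethylchroman-6-yl)propanoic acid (racemic) | COc1cc(O[Si](C(C)C)(C(C)C)C(C)C)cc(OC(=O)OC(C)(C)C)c1CC(C(O)=O)c1ccc2OC(C)(C)CCc2c1OC
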